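**Plan**

1. Retrosynthesis: after removal of four silyl groups, ring B is cut at C7'–O and C8'–H, back to a Z-benzylidene C8'=C7' and a C9 hydroxyl. C9–O is traced to C9–B, and the ring-fusion bond C8–C8' is cut to a 1-arylallyl 3-arylpropargyl ether. This enyne is cut at C7'–aryl and at O–C9', and the glycerol arm at C7''–C8''.
2. Forward: the threo side chain is built first on 4-bromo-2,6-dimethoxyphenol (aldol). The aryl bromide is then joined to the (R)-allyl propargyl ether (C7'–aryl). Ring A (C7–O–C9'–C8'–C8) closes in the borylative cyclization and ring B (C7'–O–C9–C8–C8') closes two steps later.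
3. Enabling feature: C8–C8' is the bond shared by rings A and B. Ring A needs only C7 as a resident stereocentre, and the endo syringyl group on C7' can be held as the Z geometry of a C8'=C7' benzylidene exocyclic to ring A.
4. Stereochemistry: C7 (R) comes from a Sharpless kinetic resolution; C8 from C7 during the cyclization (trans); C7' from anti selenoetherification of the Z-alkene; C8' from the enforced cis ring fusion; C7'' and C8'' (R,R, threo) from an Evans syn-aldol on the (S)-4-benzyl oxazolidinone.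

Key step: step 11

Remark: lignan numbering is used (guaiacyl unit C7–C9, central syringyl unit C7'–C9', glycerol unit C7''–C9''); the target is read as 7R,8S,7'S,8'S,7''R,8''R, that is guaiacyl exo and central syringyl endo on a cis-fused core with a threo side chain; (S)-4-benzyl-3-(chloroacetyl)oxazolidin-2-one is assumed to be a catalogue compound.

Shorthand in names: Gu = 3-methoxy-4-(triisopropylsilyloxy)phenyl; Sy = 3,5-dimethoxy-4-{[(1R,2R)-1,3-bis(tert-butyldimethylsilyloxy)-1-[3,5-dimethoxy-4-(triisopropylsilyloxy)phenyl]propan-2-yl]oxy}phenyl.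

**Route**

Step 1
Reactants: 1 vanillin
Product: 2 3-methoxy-4-(triisopropylsilyloxy)benzaldehyde
Conditions: TIPSCl, imidazole, DMF, rt
Reagents that add atoms: triisopropylsilyl chloride, CC(C)[Si](Cl)(C(C)C)C(C)C
Why: Imidazole-promoted O-silylation of a phenol (standard silyl ether formation); the triisopropylsilyl group is chosen because it should survive the Grignard reagent, NaH and aqueous NaBO3 used later and still leave with fluoride at the end.

Step 2
Reactants: 2 3-methoxy-4-(triisopropylsilyloxy)benzaldehyde; 3 vinylmagnesium bromide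
Product: 5 rac-1-[3-methoxy-4-(triisopropylsilyloxy)phenyl]prop-2-en-1-ol, via bromomagnesium alkoxide 4 (not isolated)
Conditions: THF, −78 °C to 0 °C; then pH 7 aqueous buffer
Reagents that add atoms: none
Why: 1,2-Addition of a vinyl Grignard reagent to an aryl aldehyde joins C7 to C8; the carbinol centre C7 is formed racemic and is resolved in step 3.

Step 3
Reactants: 5 rac-1-[3-methoxy-4-(triisopropylsilyloxy)phenyl]prop-2-en-1-ol
Product: 6 (1R)-1-[3-methoxy-4-(triisopropylsilyloxy)phenyl]prop-2-en-1-ol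
Conditions: Ti(OiPr)4 (20 mol %), D-(−)-diisopropyl tartrate (24 mol %), t-BuOOH (0.6 equiv), 4 Å MS, CH2Cl2, −20 °C
Reagents that add atoms: none
Why: Sharpless kinetic resolution of a secondary allylic alcohol: with the D-(−)-tartrate the (S)-carbinol is the antipode that is epoxidised quickly, so the (R)-alcohol carrying C7 of the target should be recovered unchanged at a little over half conversion.

Step 4
Reactants: 6 (1R)-1-[3-methoxy-4-(triisopropylsilyloxy)phenyl]prop-2-en-1-ol; 7 propargyl bromide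
Product: 9 (R)-1-Gu-prop-2-enyl prop-2-ynyl ether, via sodium alkoxide 8 (not isolated)
Conditions: NaH, THF, 0 °C; then 7, Bu4NI (cat.), 0 °C to rt
Reagents that add atoms: none
Why: Williamson etherification of the sodium alkoxide with a primary propargylic bromide forms the C7–O–C9' link by SN2 at C9', so the C7–O bond and its R configuration are not involved.

Step 5
Reactants: 10 4-bromo-2,6-dimethoxyphenol; 11 (S)-4-benzyl-3-(chloroacetyl)oxazolidin-2-one
Product: 12 (4S)-4-benzyl-3-[(4-bromo-2,6-dimethoxyphenoxy)acetyl]oxazolidin-2-one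
Conditions: K2CO3, NaI (cat.), MeCN, 50 °C
Reagents that add atoms: none
Why: Williamson-type SN2 displacement of chloride from an α-chloro imide by a phenoxide, assisted by iodide exchange; the hindered phenoxide should alkylate at carbon faster than it attacks the imide carbonyl, and no stereocentre is affected.

Step 6
Reactants: 13 syringaldehyde
Product: 14 3,5-dimethoxy-4-(triisopropylsilyloxy)benzaldehyde
Conditions: TIPSCl, imidazole, DMF, 50 °C
Reagents that add atoms: triisopropylsilyl chloride, CC(C)[Si](Cl)(C(C)C)C(C)C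
Why: Imidazole-promoted O-silylation of the hindered phenol, warmed because of the two flanking methoxy groups; the aldehyde is untouched.

Step 7
Reactants: 12 (4S)-4-benzyl-3-[(4-bromo-2,6-dimethoxyphenoxy)acetyl]oxazolidin-2-one; 14 3,5-dimethoxy-4-(triisopropylsilyloxy)benzaldehyde
Product: 17 (4S)-4-benzyl-3-{(2S,3R)-2-(4-bromo-2,6-dimethoxyphenoxy)-3-[3,5-dimethoxy-4-(triisopropylsilyloxy)phenyl]-3-hydroxypropanoyl}oxazolidin-2-one, via dibutylboron Z-enolate 15 (not isolated), via dibutylboron aldolate 16 (not isolated)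
Conditions: Bu2BOTf, iPr2NEt, CH2Cl2, −78 °C to 0 °C; 14, −78 °C to 0 °C; then pH 7 buffer, MeOH, H2O2, 0 °C
Reagents that add atoms: none
Why: Evans syn-aldol reaction: the Z-configured boron enolate 15 reacts through a closed chair transition state on the enolate face turned away from the benzyl group of the (S)-auxiliary, which should set C8'' and C7'' together as the syn (threo) pair, (2S,3R) in the imide, before oxidative cleavage of the boron aldolate 16.

Step 8
Reactants: 17 the syn-aldol imide
Product: 18 (1R,2R)-2-(4-bromo-2,6-dimethoxyphenoxy)-1-[3,5-dimethoxy-4-(triisopropylsilyloxy)phenyl]propane-1,3-diol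
Conditions: LiBH4, MeOH (1 equiv), THF, 0 °C
Reagents that add atoms: none
Why: Reductive cleavage of the N-acyl oxazolidinone with LiBH4 gives the primary alcohol C9'' and releases the auxiliary; neither stereocentre is touched, and the descriptors become 1R,2R only through the change in substituent priorities.

Step 9
Reactants: 18 the (1R,2R)-diol
Product: 19 (1R,2R)-2-(4-bromo-2,6-dimethoxyphenoxy)-1,3-bis(tert-butyldimethylsilyloxy)-1-[3,5-dimethoxy-4-(triisopropylsilyloxy)phenyl]propane
Conditions: TBSOTf, 2,6-lutidine, CH2Cl2, −78 °C to 0 °C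
Reagents that add atoms: tert-butyldimethylsilyl trifluoromethanesulfonate, CC(C)(C)[Si](C)(C)OS(=O)(=O)C(F)(F)F
Why: Silylation of a primary and a secondary benzylic alcohol with a silyl triflate and a hindered pyridine base is routine and masks both hydroxyls for the metal-mediated steps to come.

Step 10
Reactants: 9 (R)-1-Gu-prop-2-enyl prop-2-ynyl ether; 19 the bis-silylated aryl bromide
Product: 20 (R)-1-Gu-prop-2-enyl 3-Sy-prop-2-ynyl ether
Conditions: PdCl2(PhCN)2 (cat.), P(t-Bu)3 (cat.), CuI (cat.), iPr2NH, dioxane, rt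
Reagents that add atoms: none
Why: Sonogashira coupling: zerovalent palladium carrying the bulky, electron-rich P(t-Bu)3 inserts into the electron-rich aryl C–Br bond at room temperature and the copper acetylide of 9 delivers the alkyne, forming the C7'–aryl bond without touching the allylic ether or the silyl groups.

Step 11
Reactants: 20 (R)-1-Gu-prop-2-enyl 3-Sy-prop-2-ynyl ether; 21 bis(pinacolato)diboron
Product: 22 (2R,3R,4Z)-2-Gu-4-(Sy-methylidene)-3-[(4,4,5,5-tetramethyl-1,3,2-dioxaborolan-2-yl)methyl]tetrahydrofuran (Gu and the CH2B arm trans; Sy cis to the ring CH2–O)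
Conditions: Pd(OAc)2 (5 mol %), B2pin2 (1.2 equiv), MeOH (1 equiv), toluene, 50 °C
Reagents that add atoms: none
Why: A palladium hydride generated from Pd(OAc)2, B2pin2 and methanol adds syn across the aryl alkyne with palladium on C8', the alkenylpalladium inserts the vinyl group in a 5-exo-trig mode to form C8–C8' and ring A (C7–O–C9'–C8'–C8), and the primary alkylpalladium at C9 is borylated by B2pin2 before it can lose the C8 hydrogen. The closest known reaction type is the Pd(OAc)2-catalysed borylative cyclization of 1,6-enynes with B2pin2, which includes oxygen-tethered substrates. The one new stereocentre, C8, is controlled by C7: in the chair-like insertion transition state the guaiacyl group on the allylic carbon sits pseudo-equatorial, so the CH2B arm should end up trans to it (2R,3R in 22). The syn hydropalladation fixes the benzylidene as Z with the syringyl ring cis to C9', the relation that step 13 converts into the endo aryl group at C7'. The step needs 5-exo over 6-endo closure and borylation over β-hydride elimination; the first is secured by the three-atom ether tether, because only palladium on C8' can reach the alkene, and the second by the excess of diboron and the absence of phosphine ligands.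

Step 12
Reactants: 22 the pinacol boronate
Product: 23 [(2R,3S,4Z)-2-Gu-4-(Sy-methylidene)tetrahydrofuran-3-yl]methanol
Conditions: NaBO3·4H2O, THF/H2O, rt
Reagents that add atoms: sodium perborate, [Na+].[O-]OB=O
Why: Oxidation of a primary alkyl pinacol boronate by NaBO3 (1,2-migration from boron to oxygen) should give the C9 alcohol; the mildly basic medium spares the silyl ethers and the styrene, and C8 is not involved.

Step 13
Reactants: 23 the homoallylic alcohol
Product: 24 (1R,3aR,4R,6aS)-1-Gu-4-Sy-3a-(phenylselanyl)tetrahydro-1H,3H-furo[3,4-c]furan (cis-fused; Gu exo; Sy endo; selenium on C8')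
Conditions: PhSeCl, K2CO3, CH2Cl2, −78 °C
Reagents that add atoms: phenylselenenyl chloride, Cl[Se]c1ccccc1
Why: 5-endo-trig selenoetherification of a homoallylic alcohol: the phenylselenenyl cation adds to C8'=C7' on the face away from the C9 arm, the C9 hydroxyl opens the seleniranium ion at benzylic C7' from the opposite face, and this anti addition to the Z-alkene should close ring B with the syringyl group endo (the 7'S arrangement of the target) and selenium on the convex face at C8'.

Step 14
Reactants: 24 the ring-fusion selenide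
Product: 25 (1R,3aS,4S,6aS)-1-Gu-4-Sy-tetrahydro-1H,3H-furo[3,4-c]furan
Conditions: Bu3SnH, AIBN (cat.), toluene, 85 °C
Reagents that add atoms: none
Why: Radical deselenation with Bu3SnH: the tertiary C8' radical can only take hydrogen on the convex face because a trans-fused 3,7-dioxabicyclo[3.3.0]octane is prohibitively strained, so C8' is set S (H8' cis to H8) and C7' is untouched.

Step 15
Reactants: 25 the tetrasilylated furofuran
Product: 26 (1R,2R)-1-(4-hydroxy-3,5-dimethoxyphenyl)-2-{4-[(1S,3aS,4R,6aS)-4-(4-hydroxy-3-methoxyphenyl)tetrahydro-1H,3H-furo[3,4-c]furan-1-yl]-2,6-dimethoxyphenoxy}propane-1,3-diol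
Conditions: TBAF, AcOH, THF, 0 °C to rt
Reagents that add atoms: none
Why: Fluoride-induced desilylation removes the two aryl triisopropylsilyl ethers and the two alkyl tert-butyldimethylsilyl ethers in one operation; acetic acid buffers the phenoxides so that the benzylic ether bonds of the furofuran and all six stereocentres should stay intact.

**Compound list**

1 | vanillin | COc1cc(C=O)ccc1O | starting material
2 | 3-methoxy-4-(triisopropylsilyloxy)benzaldehyde | COc1cc(C=O)ccc1O[Si](C(C)C)(C(C)C)C(C)C | intermediate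
3 | vinylmagnesium bromide | C=C[Mg]Br | starting material
4 | bromomagnesium alkoxide of 5 | COc1cc(C(O[Mg]Br)C=C)ccc1O[Si](C(C)C)(C(C)C)C(C)C | intermediate
5 | rac-1-[3-methoxy-4-(triisopropylsilyloxy)phenyl]prop-2-en-1-ol | COc1cc(C(O)C=C)ccc1O[Si](C(C)C)(C(C)C)C(C)C | intermediate
6 | (1R)-1-[3-methoxy-4-(triisopropylsilyloxy)phenyl]prop-2-en-1-ol | COc1cc([C@@H](C=C)O)ccc1O[Si](C(C)C)(C(C)C)C(C)C | intermediate
7 | propargyl bromide | C#CCBr | starting material
8 | sodium alkoxide of 6 | COc1cc([C@@H](C=C)[O-])ccc1O[Si](C(C)C)(C(C)C)C(C)C.[Na+] | intermediate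
9 | (R)-1-Gu-prop-2-enyl prop-2-ynyl ether | COc1cc([C@@H](C=C)OCC#C)ccc1O[Si](C(C)C)(C(C)C)C(C)C | intermediate
10 | 4-bromo-2,6-dimethoxyphenol | COc1cc(Br)cc(OC)c1O | starting material
11 | (S)-4-benzyl-3-(chloroacetyl)oxazolidin-2-one | O=C(CCl)N1[C@@H](Cc2ccccc2)COC1=O | starting material
12 | (4S)-4-benzyl-3-[(4-bromo-2,6-dimethoxyphenoxy)acetyl]oxazolidin-2-one | COc1cc(Br)cc(OC)c1OCC(=O)N1[C@@H](Cc2ccccc2)COC1=O | intermediate
13 | syringaldehyde | COc1cc(C=O)cc(OC)c1O | starting material
14 | 3,5-dimethoxy-4-(triisopropylsilyloxy)benzaldehyde | COc1cc(C=O)cc(OC)c1O[Si](C(C)C)(C(C)C)C(C)C | intermediate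
15 | dibutylboron (Z)-enolate of 12 | CCCCB(CCCC)O/C(=C\Oc1c(OC)cc(Br)cc1OC)N1[C@@H](Cc2ccccc2)COC1=O | intermediate
16 | dibutylboron aldolate of 17 | COc1cc(Br)cc(OC)c1O[C@H](C(=O)N1[C@@H](Cc2ccccc2)COC1=O)[C@H](OB(CCCC)CCCC)c1cc(OC)c(O[Si](C(C)C)(C(C)C)C(C)C)c(OC)c1 | intermediate
17 | (4S)-4-benzyl-3-{(2S,3R)-2-(4-bromo-2,6-dimethoxyphenoxy)-3-[3,5-dimethoxy-4-(triisopropylsilyloxy)phenyl]-3-hydroxypropanoyl}oxazolidin-2-one | COc1cc(Br)cc(OC)c1O[C@H](C(=O)N1[C@@H](Cc2ccccc2)COC1=O)[C@H](O)c1cc(OC)c(O[Si](C(C)C)(C(C)C)C(C)C)c(OC)c1 | intermediate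
18 | (1R,2R)-2-(4-bromo-2,6-dimethoxyphenoxy)-1-[3,5-dimethoxy-4-(triisopropylsilyloxy)phenyl]propane-1,3-diol | COc1cc(Br)cc(OC)c1O[C@H](CO)[C@H](O)c1cc(OC)c(O[Si](C(C)C)(C(C)C)C(C)C)c(OC)c1 | intermediate
19 | (1R,2R)-2-(4-bromo-2,6-dimethoxyphenoxy)-1,3-bis(tert-butyldimethylsilyloxy)-1-[3,5-dimethoxy-4-(triisopropylsilyloxy)phenyl]propane | COc1cc(Br)cc(OC)c1O[C@H](CO[Si](C)(C)C(C)(C)C)[C@H](O[Si](C)(C)C(C)(C)C)c1cc(OC)c(O[Si](C(C)C)(C(C)C)C(C)C)c(OC)c1 | intermediate
20 | (R)-1-Gu-prop-2-enyl 3-Sy-prop-2-ynyl ether | COc1cc([C@@H](C=C)OCC#Cc2cc(OC)c(O[C@H](CO[Si](C)(C)C(C)(C)C)[C@H](O[Si](C)(C)C(C)(C)C)c3cc(OC)c(O[Si](C(C)C)(C(C)C)C(C)C)c(OC)c3)c(OC)c2)ccc1O[Si](C(C)C)(C(C)C)C(C)C | intermediate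
21 | bis(pinacolato)diboron | CC1(C)OB(OC1(C)C)B1OC(C)(C)C(C)(C)O1 | starting material
22 | (2R,3R,4Z)-2-Gu-4-(Sy-methylidene)-3-[(4,4,5,5-tetramethyl-1,3,2-dioxaborolan-2-yl)methyl]tetrahydrofuran | COc1cc([C@@H]2OC/C(=C\c3cc(OC)c(O[C@H](CO[Si](C)(C)C(C)(C)C)[C@H](O[Si](C)(C)C(C)(C)C)c4cc(OC)c(O[Si](C(C)C)(C(C)C)C(C)C)c(OC)c4)c(OC)c3)[C@H]2CB2OC(C)(C)C(C)(C)O2)ccc1O[Si](C(C)C)(C(C)C)C(C)C | intermediate
23 | [(2R,3S,4Z)-2-Gu-4-(Sy-methylidene)tetrahydrofuran-3-yl]methanol | COc1cc([C@@H]2OC/C(=C\c3cc(OC)c(O[C@H](CO[Si](C)(C)C(C)(C)C)[C@H](O[Si](C)(C)C(C)(C)C)c4cc(OC)c(O[Si](C(C)C)(C(C)C)C(C)C)c(OC)c4)c(OC)c3)[C@H]2CO)ccc1O[Si](C(C)C)(C(C)C)C(C)C | intermediate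
24 | (1R,3aR,4R,6aS)-1-Gu-4-Sy-3a-(phenylselanyl)tetrahydro-1H,3H-furo[3,4-c]furan | COc1cc([C@@H]2OC[C@]3([Se]c4ccccc4)[C@H]2CO[C@@H]3c2cc(OC)c(O[C@H](CO[Si](C)(C)C(C)(C)C)[C@H](O[Si](C)(C)C(C)(C)C)c3cc(OC)c(O[Si](C(C)C)(C(C)C)C(C)C)c(OC)c3)c(OC)c2)ccc1O[Si](C(C)C)(C(C)C)C(C)C | intermediate
25 | (1R,3aS,4S,6aS)-1-Gu-4-Sy-tetrahydro-1H,3H-furo[3,4-c]furan | COc1cc([C@@H]2OC[C@@H]3[C@H]2CO[C@@H]3c2cc(OC)c(O[C@H](CO[Si](C)(C)C(C)(C)C)[C@H](O[Si](C)(C)C(C)(C)C)c3cc(OC)c(O[Si](C(C)C)(C(C)C)C(C)C)c(OC)c3)c(OC)c2)ccc1O[Si](C(C)C)(C(C)C)C(C)C | intermediate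
26 | (1R,2R)-1-(4-hydroxy-3,5-dimethoxyphenyl)-2-{4-[(1S,3aS,4R,6aS)-4-(4-hydroxy-3-methoxyphenyl)tetrahydro-1H,3H-furo[3,4-c]furan-1-yl]-2,6-dimethoxyphenoxy}propane-1,3-diol | COc1cc([C@@H]2OC[C@@H]3[C@H]2CO[C@@H]3c2cc(OC)c(O[C@H](CO)[C@H](O)c3cc(OC)c(O)c(OC)c3)c(OC)c2)ccc1O | target

**Totals and risks**

Total step count: 15.
Longest linear sequence: 10 steps (steps 5, 7, 8, 9, 10, 11, 12, 13, 14, 15 from phenol 10; the branch from vanillin, steps 1 to 4 and 10 to 15, is equally long).

Steps most likely to fail: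

Step 11. The alkylpalladium at C9 may lose the C8 hydrogen faster than it is borylated, so that the enyne cycloisomerises without taking up boron. The insertion may also discriminate poorly between the two faces at C8, or palladium may ionise the doubly activated C7–O bond. The fallback sets out from enyne 20 and moves the ring closure from the hydropalladation manifold to a rhodium-catalysed cyclization/hydroboration. [Rh(cod)2]SbF6 with BINAP and catecholborane in 1,2-dichloroethane should join C8 to C8' and place boron on C9 with the same Z-benzylidene, giving the catechol boronate (2R,3R,4Z)-3-[(1,3,2-benzodioxaborol-2-yl)methyl]-2-Gu-4-(Sy-methylidene)tetrahydrofuran F1. The chiral diphosphine adds catalyst control over C8 to the substrate bias, and both antipodes of BINAP would be tried to find the matched pairing. Without isolation F1 is oxidised with NaBO3·4H2O, which returns to the route at alcohol 23 and makes step 12 unnecessary.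

Step 13. The seleniranium ion may open to a free benzylic cation, stabilised by the electron-rich syringyl ring, before the hydroxyl arrives; this would erase the anti relationship and scramble C7'. Electrophilic selenenylation of the activated arenes may compete. The fallback sets out from alcohol 23 and makes the C7'–O bond by reduction of an oxocarbenium ion instead of by addition to the alkene. Hydroboration with BH3·THF and oxidation with NaBO3·4H2O put a hydroxyl on the benzylic carbon C7' and give the 1,4-diol [(2R,3S)-2-Gu-4-[hydroxy(Sy)methyl]tetrahydrofuran-3-yl]methanol F2, in which the configuration at C8' and C7' is immaterial. MnO2 oxidises only the benzylic carbinol, and the resulting aryl ketone, whose α-carbon C8' can epimerise, should settle as the cis-fused lactol (1R,3aS,6aS)-1-Gu-4-Sy-tetrahydro-1H,3H-furo[3,4-c]furan-4-ol F3. Et3SiH with BF3·OEt2 at −78 °C then ionises the lactol and delivers hydride to the convex face of the bicyclic oxocarbenium ion, which places the aryl group endo and comes back to the route at 25, so that steps 13 and 14 are both bypassed.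

Step 10. Slow oxidative addition of zerovalent palladium into the electron-rich aryl bromide would leave the terminal alkyne of 9 exposed to copper-mediated oxidative dimerisation and the enyne to metal-induced isomerisation, at the point where two advanced fragments are at stake. The fallback reverses the order of bond formation so that the ether, not the aryl–alkyne bond, is made last. Setting out from aryl bromide 19, Sonogashira coupling with an excess of propargyl alcohol, which tolerates heating, gives 3-Sy-prop-2-yn-1-ol F4. CBr4 and PPh3 convert it into 3-Sy-prop-2-ynyl bromide F5. Alkylation of the sodium alkoxide 8, generated from alcohol 6 with NaH, with this bromide then returns to the route at enyne 20, and compound 9 is no longer needed.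

Further compounds
F1 | step 11 | (2R,3R,4Z)-3-[(1,3,2-benzodioxaborol-2-yl)methyl]-2-Gu-4-(Sy-methylidene)tetrahydrofuran | COc1cc([C@@H]2OC/C(=C\c3cc(OC)c(O[C@H](CO[Si](C)(C)C(C)(C)C)[C@H](O[Si](C)(C)C(C)(C)C)c4cc(OC)c(O[Si](C(C)C)(C(C)C)C(C)C)c(OC)c4)c(OC)c3)[C@H]2CB2Oc3ccccc3O2)ccc1O[Si](C(C)C)(C(C)C)C(C)C
F2 | step 13 | [(2R,3S)-2-Gu-4-[hydroxy(Sy)methyl]tetrahydrofuran-3-yl]methanol | COc1cc([C@@H]2OCC(C(O)c3cc(OC)c(O[C@H](CO[Si](C)(C)C(C)(C)C)[C@H](O[Si](C)(C)C(C)(C)C)c4cc(OC)c(O[Si](C(C)C)(C(C)C)C(C)C)c(OC)c4)c(OC)c3)[C@H]2CO)ccc1O[Si](C(C)C)(C(C)C)C(C)C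
F3 | step 13 | (1R,3aS,6aS)-1-Gu-4-Sy-tetrahydro-1H,3H-furo[3,4-c]furan-4-ol | COc1cc([C@@H]2OC[C@@H]3[C@H]2COC3(O)c2cc(OC)c(O[C@H](CO[Si](C)(C)C(C)(C)C)[C@H](O[Si](C)(C)C(C)(C)C)c3cc(OC)c(O[Si](C(C)C)(C(C)C)C(C)C)c(OC)c3)c(OC)c2)ccc1O[Si](C(C)C)(C(C)C)C(C)C
F4 | step 10 | 3-Sy-prop-2-yn-1-ol | OCC#Cc1cc(OC)c(O[C@H](CO[Si](C)(C)C(C)(C)C)[C@H](O[Si](C)(C)C(C)(C)C)c2cc(OC)c(O[Si](C(C)C)(C(C)C)C(C)C)c(OC)c2)c(OC)c1
F5 | step 10 | 3-Sy-prop-2-ynyl bromide | BrCC#Cc1cc(OC)c(O[C@H](CO[Si](C)(C)C(C)(C)C)[C@H](O[Si](C)(C)C(C)(C)C)c2cc(OC)c(O[Si](C(C)C)(C(C)C)C(C)C)c(OC)c2)c(OC)c1
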